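**Retrosynthetic overview**
- The target comes from global desilylation of its tetrakis(triethylsilyl) ether.
- Pyran ring B is disconnected by an oxa-6π electrocyclisation of a (Z)-1-oxatriene (O=C3–C4=C4a–C8a=C1H2), followed by C5→C8a prototropy that sets C8a under control of C7/C8.
- Carbocycle A is formed first, in the same flask, by a 6-exo-dig Michael addition of a methyl ketone enolate onto the ynone of an acyclic C19 precursor.
- That precursor comes from an acyl Sonogashira union of a side-chain enoic acid (from D-isoleucine; C3' by chelation-controlled vinyl addition) with an enyne methyl ketone (from D-tartrate acetonide; C7 by Seebach methylation).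
- Ring order: A, then B.

Assumption: D-isoleucine (1) and dimethyl 2,3-O-isopropylidene-D-tartrate (8) are taken as the purchased chiral materials; labels C1–C8a (core) and C1'–C7' (side chain) follow the target numbering.

**Route**

Step 1
Reactants: 1 D-isoleucine ((2R,3R)-2-amino-3-methylpentanoic acid)
Product: 2 (2R,3R)-2-hydroxy-3-methylpentanoic acid
Conditions: NaNO2, 1 M H2SO4, H2O, 0 °C → rt
Reagents that add atoms: water, O
Why: Diazotisation of the α-amino acid (van Slyke-type deamination) goes through an α-lactone with double inversion, so OH replaces NH2 with net retention at C2 and the C3 centre is untouched.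

Step 2
Reactants: 2 (2R,3R)-2-hydroxy-3-methylpentanoic acid
Product: 3 (3R,4R)-3-hydroxy-4-methylhexan-2-one
Conditions: MeLi (3.5 equiv), THF, 0 °C → rt; inverse quench into cold 1 M HCl
Reagents that add atoms: methyllithium, [Li]C
Why: Addition of an organolithium to the lithium carboxylate (Gilman–van Ess ketone synthesis) stops at the dilithium gem-diolate, which collapses to the methyl ketone only on the acidic quench, while the α-carbinol is held as its lithium alkoxide so that neither stereocentre is disturbed.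

Step 3
Reactants: 3 (3R,4R)-3-hydroxy-4-methylhexan-2-one
Product: 4 (3R,4R,5R)-3,5-dimethylhept-1-ene-3,4-diol
Conditions: CH2=CHMgBr (3 equiv), THF, −78 → 0 °C; aq. NH4Cl
Reagents that add atoms: vinylmagnesium bromide, C=C[Mg]Br
Why: Grignard addition under Cram chelate control, in which the magnesium alkoxide and the carbonyl oxygen form a five-membered chelate and the vinyl group attacks the face opposite the sec-butyl group, sets the tertiary carbinol (3R; C3' of the target) from the purchased C4' centre.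

Step 4
Reactants: 4 (3R,4R,5R)-3,5-dimethylhept-1-ene-3,4-diol
Product: 5 (2E,4R,5R,6R)-4,5-dihydroxy-4,6-dimethyloct-2-enoic acid
Conditions: acrylic acid (3 equiv), second-generation Hoveyda–Grubbs catalyst [RuCl2(=CH-C6H4-2-OiPr)(H2IMes)] (5 mol%), CH2Cl2, 40 °C
Reagents that add atoms: acrylic acid, C=CC(=O)O
Why: Olefin cross-metathesis of the monosubstituted alkene of the free tertiary allylic alcohol with excess acrylic acid gives the thermodynamically favoured E-enoic acid and creates no stereocentre.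

Step 5
Reactants: 5 (2E,4R,5R,6R)-4,5-dihydroxy-4,6-dimethyloct-2-enoic acid
Product: 7 (2E,4R,5R,6R)-4,6-dimethyl-4,5-bis(triethylsilyloxy)oct-2-enoic acid, via triethylsilyl ester 6 (not isolated)
Conditions: Et3SiOTf (3.5 equiv), 2,6-lutidine, CH2Cl2, −78 → 0 °C; then H2O/MeOH/THF, rt
Reagents that add atoms: triethylsilyl trifluoromethanesulfonate, CC[Si](CC)(CC)OS(=O)(=O)C(F)(F)F
Why: Silylation with a silyl triflate and a hindered pyridine base caps the secondary and the tertiary alcohol, and the labile silyl ester formed alongside is hydrolysed selectively by aqueous methanol to return the free acid.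

Step 6
Reactants: 8 dimethyl (4S,5S)-2,2-dimethyl-1,3-dioxolane-4,5-dicarboxylate (dimethyl 2,3-O-isopropylidene-D-tartrate)
Product: 9 dimethyl (4S,5S)-2,2,4-trimethyl-1,3-dioxolane-4,5-dicarboxylate
Conditions: LiN(iPr)2 (1.05 equiv), THF/DMPU, −78 °C; MeI, −78 °C
Reagents that add atoms: iodomethane, CI
Why: Seebach alkylation of the tartrate acetonide ester enolate, in which the electrophile enters cis to the neighbouring ester so that the trans-diester is kept (net retention), places the new quaternary centre (C7 of the target) under control of the purchased tartrate centres.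

Step 7
Reactants: 9 dimethyl (4S,5S)-2,2,4-trimethyl-1,3-dioxolane-4,5-dicarboxylate
Product: 10 methyl (4S,5S)-2,2,4-trimethyl-5-[3-(trimethylsilyl)prop-2-ynoyl]-1,3-dioxolane-4-carboxylate
Conditions: Me3SiC≡CH (1.15 equiv), n-BuLi (1.1 equiv), THF, −78 °C; BF3·OEt2 (1.2 equiv); then 9, −78 °C
Reagents that add atoms: ethynyltrimethylsilane, C#C[Si](C)(C)C
Why: BF3-mediated acylation of a lithium acetylide by an ester (Yamaguchi–Hirao ynone synthesis) takes place only at the ester on the tertiary carbon because the ester on the quaternary carbon is neopentyl-like, and the weakly basic alkynylborate leaves the adjacent stereocentre (C8) unepimerised.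

Step 8
Reactants: 10 methyl (4S,5S)-2,2,4-trimethyl-5-[3-(trimethylsilyl)prop-2-ynoyl]-1,3-dioxolane-4-carboxylate
Product: 11 methyl (4S,5R)-2,2,4-trimethyl-5-[4-(trimethylsilyl)but-1-en-3-yn-2-yl]-1,3-dioxolane-4-carboxylate
Conditions: Ph3PCH3Br (1.3 equiv), KN(SiMe3)2 (1.2 equiv), THF, 0 °C; then 10, −78 → 0 °C
Reagents that add atoms: methyltriphenylphosphonium bromide, C[P+](c1ccccc1)(c1ccccc1)c1ccccc1.[Br-]
Why: Wittig methylenation with the non-stabilised ylide (no free base left) adds 1,2 to the ynone carbonyl, whose β-carbon is shielded by silicon, and leaves the ester alone; the change of the C5 descriptor from S to R is only a change of CIP priorities.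

Step 9
Reactants: 11 methyl (4S,5R)-2,2,4-trimethyl-5-[4-(trimethylsilyl)but-1-en-3-yn-2-yl]-1,3-dioxolane-4-carboxylate
Product: 13 1-[(4S,5R)-5-(but-1-en-3-yn-2-yl)-2,2,4-trimethyl-1,3-dioxolan-4-yl]ethan-1-one, via bis-silyl ketone 12 (not isolated)
Conditions: Me3SiCH2Li (2.5 equiv), THF/pentane, −78 → 0 °C; then MeOH, K2CO3 (cat.), rt
Reagents that add atoms: (trimethylsilyl)methyllithium, C[Si](C)(C)C[Li]
Why: Addition of Me3SiCH2Li to the hindered ester gives the α-silyl ketone, which is at once deprotonated to its enolate and so cannot add a second equivalent, and K2CO3/MeOH then cleaves both C–Si bonds (protodesilylation) to unveil the methyl ketone and the terminal alkyne in one pot.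

Step 10
Reactants: 13 1-[(4S,5R)-5-(but-1-en-3-yn-2-yl)-2,2,4-trimethyl-1,3-dioxolan-4-yl]ethan-1-one
Product: 14 (3S,4R)-3,4-dihydroxy-3-methyl-5-methylidenehept-6-yn-2-one
Conditions: CF3CO2H/H2O/THF, 0 °C → rt
Reagents that add atoms: none
Why: Acid-catalysed acetal hydrolysis of the dioxolane releases the diol, the enyne and the α-hydroxy ketone being stable to aqueous trifluoroacetic acid at room temperature.

Step 11
Reactants: 14 (3S,4R)-3,4-dihydroxy-3-methyl-5-methylidenehept-6-yn-2-one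
Product: 15 (3S,4R)-3-methyl-5-methylidene-3,4-bis(triethylsilyloxy)hept-6-yn-2-one
Conditions: Et3SiOTf (2.5 equiv), 2,6-lutidine, CH2Cl2, −78 → 0 °C
Reagents that add atoms: triethylsilyl trifluoromethanesulfonate, CC[Si](CC)(CC)OS(=O)(=O)C(F)(F)F
Why: Silylation of both hydroxyls at low temperature (no ketone enolisation) installs two bulky base-stable ethers that block oxa-Michael addition in step 13 and bias ring A towards the trans-diaxial arrangement used for C8a control.

Step 12
Reactants: 7 (2E,4R,5R,6R)-4,6-dimethyl-4,5-bis(triethylsilyloxy)oct-2-enoic acid; 15 (3S,4R)-3-methyl-5-methylidene-3,4-bis(triethylsilyloxy)hept-6-yn-2-one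
Product: 17 (3S,4R,9E,11R,12R,13R)-3,11,13-trimethyl-5-methylidene-3,4,11,12-tetrakis(triethylsilyloxy)pentadec-9-en-6-yne-2,8-dione, via acid chloride 16 (not isolated)
Conditions: 7, Me2C=C(Cl)NMe2 (1.1 equiv), CH2Cl2, 0 °C → rt; evaporate; then 15, PdCl2(PPh3)2 (2 mol%), CuI (4 mol%), Et3N (1.3 equiv), THF, rt
Reagents that add atoms: none
Why: The acid is converted under neutral conditions to the acid chloride (Ghosez reagent, silyl ethers untouched) and joined to the terminal alkyne by a copper-cocatalysed acyl Sonogashira coupling, which tolerates the methyl ketone that a lithium acetylide would not.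

Step 13
Reactants: 17 (3S,4R,9E,11R,12R,13R)-3,11,13-trimethyl-5-methylidene-3,4,11,12-tetrakis(triethylsilyloxy)pentadec-9-en-6-yne-2,8-dione
Product: 20 (7S,8R,8aS)-3-[(1E,3R,4R,5R)-3,5-dimethyl-3,4-bis(triethylsilyloxy)hept-1-en-1-yl]-7-methyl-7,8-bis(triethylsilyloxy)-1,7,8,8a-tetrahydro-6H-isochromen-6-one, via Z-dienone 18 (not isolated), via 2H-pyran 19 (not isolated)
Conditions: KN(SiMe3)2 (1.05 equiv), THF, −78 → −20 °C; AcOH (1.1 equiv); then DBU (0.2 equiv), rt
Reagents that add atoms: none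
Why: The potassium enolate of the methyl ketone adds to the ynone β-carbon in a 6-exo-dig intramolecular Michael reaction to close carbocycle A, the derived (Z)-1-oxatriene 18 closes to the 2H-pyran 19 by a thermal oxa-6π electrocyclisation that forms ring B, and amine-mediated prototropy (C5 to C8a) then gives the fully conjugated vinylogous ester, the proton entering C8a anti to the pseudoaxial C8 silyloxy group (A(1,2) strain holds the trans-bis-silyl ether diaxial) to give 8aS, which should also be the thermodynamic epimer under these equilibrating conditions.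

Step 14
Reactants: 20 (7S,8R,8aS)-3-[(1E,3R,4R,5R)-3,5-dimethyl-3,4-bis(triethylsilyloxy)hept-1-en-1-yl]-7-methyl-7,8-bis(triethylsilyloxy)-1,7,8,8a-tetrahydro-6H-isochromen-6-one
Product: 21 (7S,8R,8aS)-3-[(1E,3R,4R,5R)-3,4-dihydroxy-3,5-dimethylhept-1-en-1-yl]-7,8-dihydroxy-7-methyl-1,7,8,8a-tetrahydro-6H-isochromen-6-one
Conditions: HF·pyridine, pyridine, THF, 0 °C → rt
Reagents that add atoms: none
Why: Fluoride-driven cleavage of the four Si–O bonds with pyridine-buffered HF·pyridine frees the two secondary and two tertiary alcohols without base that could epimerise C8a and without acid strong enough to ionise the tertiary allylic alcohol.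

**Compound list**

1 | D-isoleucine, (2R,3R)-2-amino-3-methylpentanoic acid | CC[C@@H](C)[C@@H](N)C(=O)O | starting material
2 | (2R,3R)-2-hydroxy-3-methylpentanoic acid | CC[C@@H](C)[C@@H](O)C(=O)O | intermediate
3 | (3R,4R)-3-hydroxy-4-methylhexan-2-one | CC[C@@H](C)[C@@H](O)C(C)=O | intermediate
4 | (3R,4R,5R)-3,5-dimethylhept-1-ene-3,4-diol | CC[C@@H](C)[C@@H](O)[C@](C)(O)C=C | intermediate
5 | (2E,4R,5R,6R)-4,5-dihydroxy-4,6-dimethyloct-2-enoic acid | CC[C@@H](C)[C@@H](O)[C@](C)(O)/C=C/C(=O)O | intermediate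
6 | triethylsilyl (2E,4R,5R,6R)-4,6-dimethyl-4,5-bis(triethylsilyloxy)oct-2-enoate | CC[C@@H](C)[C@@H](O[Si](CC)(CC)CC)[C@](C)(O[Si](CC)(CC)CC)/C=C/C(=O)O[Si](CC)(CC)CC | intermediate
7 | (2E,4R,5R,6R)-4,6-dimethyl-4,5-bis(triethylsilyloxy)oct-2-enoic acid | CC[C@@H](C)[C@@H](O[Si](CC)(CC)CC)[C@](C)(O[Si](CC)(CC)CC)/C=C/C(=O)O | intermediate
8 | dimethyl (4S,5S)-2,2-dimethyl-1,3-dioxolane-4,5-dicarboxylate | COC(=O)[C@H]1OC(C)(C)O[C@@H]1C(=O)OC | starting material
9 | dimethyl (4S,5S)-2,2,4-trimethyl-1,3-dioxolane-4,5-dicarboxylate | COC(=O)[C@H]1OC(C)(C)O[C@]1(C)C(=O)OC | intermediate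
10 | methyl (4S,5S)-2,2,4-trimethyl-5-[3-(trimethylsilyl)prop-2-ynoyl]-1,3-dioxolane-4-carboxylate | C[Si](C)(C)C#CC(=O)[C@H]1OC(C)(C)O[C@]1(C)C(=O)OC | intermediate
11 | methyl (4S,5R)-2,2,4-trimethyl-5-[4-(trimethylsilyl)but-1-en-3-yn-2-yl]-1,3-dioxolane-4-carboxylate | C[Si](C)(C)C#CC(=C)[C@H]1OC(C)(C)O[C@]1(C)C(=O)OC | intermediate
12 | 1-{(4S,5R)-2,2,4-trimethyl-5-[4-(trimethylsilyl)but-1-en-3-yn-2-yl]-1,3-dioxolan-4-yl}-2-(trimethylsilyl)ethan-1-one | C[Si](C)(C)C#CC(=C)[C@H]1OC(C)(C)O[C@]1(C)C(=O)C[Si](C)(C)C | intermediate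
13 | 1-[(4S,5R)-5-(but-1-en-3-yn-2-yl)-2,2,4-trimethyl-1,3-dioxolan-4-yl]ethan-1-one | C#CC(=C)[C@H]1OC(C)(C)O[C@]1(C)C(C)=O | intermediate
14 | (3S,4R)-3,4-dihydroxy-3-methyl-5-methylidenehept-6-yn-2-one | C#CC(=C)[C@@H](O)[C@](C)(O)C(C)=O | intermediate
15 | (3S,4R)-3-methyl-5-methylidene-3,4-bis(triethylsilyloxy)hept-6-yn-2-one | C#CC(=C)[C@@H](O[Si](CC)(CC)CC)[C@](C)(O[Si](CC)(CC)CC)C(C)=O | intermediate
16 | (2E,4R,5R,6R)-4,6-dimethyl-4,5-bis(triethylsilyloxy)oct-2-enoyl chloride | CC[C@@H](C)[C@@H](O[Si](CC)(CC)CC)[C@](C)(O[Si](CC)(CC)CC)/C=C/C(Cl)=O | intermediate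
17 | (3S,4R,9E,11R,12R,13R)-3,11,13-trimethyl-5-methylidene-3,4,11,12-tetrakis(triethylsilyloxy)pentadec-9-en-6-yne-2,8-dione | CC[C@@H](C)[C@@H](O[Si](CC)(CC)CC)[C@](C)(O[Si](CC)(CC)CC)/C=C/C(=O)C#CC(=C)[C@@H](O[Si](CC)(CC)CC)[C@](C)(O[Si](CC)(CC)CC)C(C)=O | intermediate
18 | (2S,3R,5Z)-5-[(3E,5R,6R,7R)-5,7-dimethyl-2-oxo-5,6-bis(triethylsilyloxy)non-3-en-1-ylidene]-2-methyl-4-methylidene-2,3-bis(triethylsilyloxy)cyclohexan-1-one | CC[C@@H](C)[C@@H](O[Si](CC)(CC)CC)[C@](C)(O[Si](CC)(CC)CC)/C=C/C(=O)/C=C1/CC(=O)[C@@](C)(O[Si](CC)(CC)CC)[C@H](O[Si](CC)(CC)CC)C1=C | intermediate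
19 | (7S,8R)-3-[(1E,3R,4R,5R)-3,5-dimethyl-3,4-bis(triethylsilyloxy)hept-1-en-1-yl]-7-methyl-7,8-bis(triethylsilyloxy)-7,8-dihydro-1H-isochromen-6(5H)-one | CC[C@@H](C)[C@@H](O[Si](CC)(CC)CC)[C@](C)(O[Si](CC)(CC)CC)/C=C/C1=CC2=C(CO1)[C@@H](O[Si](CC)(CC)CC)[C@](C)(O[Si](CC)(CC)CC)C(=O)C2 | intermediate
20 | (7S,8R,8aS)-3-[(1E,3R,4R,5R)-3,5-dimethyl-3,4-bis(triethylsilyloxy)hept-1-en-1-yl]-7-methyl-7,8-bis(triethylsilyloxy)-1,7,8,8a-tetrahydro-6H-isochromen-6-one | CC[C@@H](C)[C@@H](O[Si](CC)(CC)CC)[C@](C)(O[Si](CC)(CC)CC)/C=C/C1=CC2=CC(=O)[C@@](C)(O[Si](CC)(CC)CC)[C@H](O[Si](CC)(CC)CC)[C@@H]2CO1 | intermediate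
21 | (7S,8R,8aS)-3-[(1E,3R,4R,5R)-3,4-dihydroxy-3,5-dimethylhept-1-en-1-yl]-7,8-dihydroxy-7-methyl-1,7,8,8a-tetrahydro-6H-isochromen-6-one | CC[C@@H](C)[C@@H](O)[C@](C)(O)/C=C/C1=CC2=CC(=O)[C@@](C)(O)[C@H](O)[C@@H]2CO1 | target

**Step count and risks**

Total step count: 14. Longest linear sequence: 9 steps (steps 6–14, from 8); the side-chain branch is 8 steps (steps 1–5, then 12–14).

The three steps most likely to fail:

Step 13 (ring A closure, electrocyclisation and C8a protonation in one flask). The strong-base Michael addition may be upset by competing attack on the dienyl ynone. The fallback avoids the potassium enolate; it sets out from 17 and comes back to the route at 20. Soft enolisation of the methyl ketone (Me3SiOTf, Et3N, CH2Cl2, −78 °C) gives the trimethylsilyl enol ether (3S,4R,9E,11R,12R,13R)-3,11,13-trimethyl-5-methylidene-3,4,11,12-tetrakis(triethylsilyloxy)-2-(trimethylsilyloxy)pentadeca-1,9-dien-6-yn-8-one F1. ZnI2 in CH2Cl2 then triggers an intramolecular Mukaiyama–Michael addition onto the ynone (6-exo-dig). After aqueous work-up the resulting dienone 18 is stirred with DBU as before, so that electrocyclisation to 19 and prototropy deliver 20.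

Step 7 (mono-alkynylation of one of two methyl esters). Over-addition or enolisation next to the reacting ester could erode yield or the C8 centre. The fallback is a two-stage acyl transfer that sets out from 9 and comes back at 10. The unhindered ester is converted selectively with MeNH(OMe)·HCl and i-PrMgCl (THF, −20 °C) into the Weinreb amide methyl (4S,5S)-5-[methoxy(methyl)carbamoyl]-2,2,4-trimethyl-1,3-dioxolane-4-carboxylate F2. LiC≡CSiMe3 (THF, −78 → 0 °C) then adds once through the chelated tetrahedral intermediate to give 10.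

Step 9 (hindered ester to methyl ketone beside an enyne). The organolithium may react sluggishly at the neopentyl-like ester or attack the enyne. The fallback is a redox sequence that sets out from 11 and comes back at 13. Reduction with i-Bu2AlH (CH2Cl2, −78 °C) gives the aldehyde (4S,5R)-2,2,4-trimethyl-5-[4-(trimethylsilyl)but-1-en-3-yn-2-yl]-1,3-dioxolane-4-carbaldehyde F3. MeMgBr (THF, −78 °C) gives the carbinol 1-{(4R,5R)-2,2,4-trimethyl-5-[4-(trimethylsilyl)but-1-en-3-yn-2-yl]-1,3-dioxolan-4-yl}ethan-1-ol F4 as an inconsequential epimer mixture. Dess–Martin periodinane oxidation gives the ketone 1-{(4S,5R)-2,2,4-trimethyl-5-[4-(trimethylsilyl)but-1-en-3-yn-2-yl]-1,3-dioxolan-4-yl}ethan-1-one F5, and K2CO3/MeOH removes the alkynyl silyl group to give 13.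

**Further compounds**

F1 | step 13 | (3S,4R,9E,11R,12R,13R)-3,11,13-trimethyl-5-methylidene-3,4,11,12-tetrakis(triethylsilyloxy)-2-(trimethylsilyloxy)pentadeca-1,9-dien-6-yn-8-one | CC[C@@H](C)[C@@H](O[Si](CC)(CC)CC)[C@](C)(O[Si](CC)(CC)CC)/C=C/C(=O)C#CC(=C)[C@@H](O[Si](CC)(CC)CC)[C@](C)(O[Si](CC)(CC)CC)C(=C)O[Si](C)(C)C
F2 | step 7 | methyl (4S,5S)-5-[methoxy(methyl)carbamoyl]-2,2,4-trimethyl-1,3-dioxolane-4-carboxylate | CON(C)C(=O)[C@H]1OC(C)(C)O[C@]1(C)C(=O)OC
F3 | step 9 | (4S,5R)-2,2,4-trimethyl-5-[4-(trimethylsilyl)but-1-en-3-yn-2-yl]-1,3-dioxolane-4-carbaldehyde | C[Si](C)(C)C#CC(=C)[C@H]1OC(C)(C)O[C@]1(C)C=O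
F4 | step 9 | 1-{(4R,5R)-2,2,4-trimethyl-5-[4-(trimethylsilyl)but-1-en-3-yn-2-yl]-1,3-dioxolan-4-yl}ethan-1-ol (carbinol epimers) | C[Si](C)(C)C#CC(=C)[C@H]1OC(C)(C)O[C@]1(C)C(C)O
F5 | step 9 | 1-{(4S,5R)-2,2,4-trimethyl-5-[4-(trimethylsilyl)but-1-en-3-yn-2-yl]-1,3-dioxolan-4-yl}ethan-1-one | C[Si](C)(C)C#CC(=C)[C@H]1OC(C)(C)O[C@]1(C)C(C)=O
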